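The reading is wanted at 3.0 h, yet the flask, Saturday's, has been followed to 50.0 min, so its late course must be reckoned from Monday's run, which has less solid reagent.

the same everywhere: substrate 1.5 M (in portions, 2)

|  | solid reagent | remark | time |
|---|---|---|---|
| Saturday's | 1.2 M | the very flask that is asked about, followed so far; portions every 20 min |  |
| Monday's | 0.80 M | run made earlier; portions every 20 min |  |
| flask | 1.20 M | the portions of substrate follow each other after 20 min, the first at the start | 3.0 h |

Saturday's run (percent of the substrate charged)

| time / min | substrate / % | target / % | intermediate A / % |
|---|---|---|---|
| 4.00 | 41 | 0 | 0 |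
| 8.00 | 37 | 0 | 2 |
| 12.0 | 33 | 0 | 2 |
| 20.0 | 30 | 2 | 1 |
| 30.0 | 67 | 0 | 7 |
| 50.0 | 57 | 1 | 14 |

Monday's run (percent of the substrate charged)

| time / h | substrate / % | target / % | intermediate A / % |
|---|---|---|---|
| 0.200 | 36 | 2 | 3 |
| 0.667 | 63 | 0 | 13 |
| 1.00 | 61 | 3 | 18 |
| 1.50 | 52 | 2 | 20 |
| 2.50 | 48 | 5 | 20 |
| 3.00 | 49 | 3 | 19 |

(readings scatter by 2 percentage points)

- percentages count the substrate that a species holds: one idle adduct counts as two
- target is meant together with its idle adduct
- solid, in amounts per volume of the solution: solid reagent
- what was read earlier has a scatter of 2 percentage points, one standard deviation
- on the list of suspects stand: substrate + partner <-> intermediate A; substrate + target <-> idle adduct; substrate <-> intermediate B; intermediate B <-> target; solid reagent <-> partner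
- at the start none of the solid reagent is in solution
- what has gone from substrate into another species counts as reacted, even if it can come back
- in an amount of target, one idle adduct counts as one target
- the reaction counts as stopped when no species that holds the substrate changes by six tenths of a point or more over the second half of the time

* the state of affairs at 3.0 h: stopped, and by what, or still going (for what has run out or reacted, a solid counts together with what of it has only dissolved) (forward and back rates have come level / it is still moving / all of the substrate has reacted / the partner has run out first)
* how much of the substrate has reacted by 3.0 h
* how much target there is at 3.0 h, in percent of the substrate charged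
* how much intermediate A there is at 3.0 h, in percent of the substrate charged

I read Monday's table downward. Intermediate A stands at 20% at 1.50 h and 19% at 3.00 h, while substrate goes from 52% to 49%. I read that near-level ratio as a sign of a reversible pairing of substrate with partner.

Column against column, Saturday's 14% at 50.0 min lies between Monday's 13% at 0.667 h and 18% at 1.00 h, so the early rows do not yet show the extra solid. I expect it to show later, through free partner.

I assume that Monday's solid has dissolved by its last row, so free partner is the charge less what intermediate A holds, 0.515 M. That row then gives 0.753 L mol⁻¹ for the pairing quotient, an apparent equilibrium constant: intermediate A over substrate, per unit of free partner. It is a reading and carries the scatter.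

For the flask I borrow Monday's substrate and put in the larger charge of solid. My own figure is then 28.5% intermediate A, on the high side if some solid stays undissolved.

The forecast says “Saturday should follow Monday's curve”. Its state at the end reads: it is still moving. Its numbers are conversion 51% (48% to 55%), target 4% (2% to 7%) and intermediate A 20% (17.5% to 23%).

The flask's state at the end reads: it is still moving. It gives conversion 54.2%, target 6.00% and intermediate A 25.4%, which is higher than the top of the forecast's range.

    substrate + partner ⇌ intermediate A (K = 0.800 L mol⁻¹, k = 0.00550 L mol⁻¹ s⁻¹)
    substrate + target ⇌ idle adduct, settled at all times (K = 16.0 L mol⁻¹)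
    substrate ⇌ intermediate B (K = 0.380, k = 0.00120 s⁻¹)
    intermediate B ⇌ target (K = 2.30, k = 2.90 × 10⁻⁵ s⁻¹)
    solid reagent ⇌ partner, rate k5*(cs5 - [partner]) while solid is left; crystals form when [partner] > cs5 (solubility = 0.870 M, k = 2.20 × 10⁻⁴ s⁻¹)

The flask holds 0.694 M of free partner at 3.00 h, and 0.753 L mol⁻¹ applied to that and its 45.8% substrate gives 23.9% intermediate A against 25.4%. The neighbour with 0.48 M solid reagent, undissolved solid at 0%, reckoned from its charge and its 54.4% substrate, gives 12.2% against 12.6%. The way back from intermediate A, with that from intermediate B, holds the flask's conversion at 54.2%, in part: without the first, the same run reaches 89.4%.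

The runs stem from a simulated flask on assumed constants; the scatter is artificial.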